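## Structural features

The target is a hydroazulene sesquiterpene joined through one benzylic methine to a fully substituted phloroglucinol dialdehyde. Locants used throughout: cyclopentane C1–C5 (C1 and C5 are the fusion atoms, C4 is quaternary and carries a methyl group); cycloheptene C5=C6–C7–C8–C9–C10–C1 (2-hydroxypropan-2-yl on C7, methyl on C10); side-chain carbon C9' (H, isobutyl) between C4 and arene carbon C1'; arene C1'–C6' with OH on C2', C4', C6' and CHO on C3', C5'. There are five stereocentres: C1 and C10 are adjacent, C7 is allylic to the trisubstituted C5=C6 alkene, and the quaternary C4 stands next to the benzylic C9'. The fragile groups are the tertiary homoallylic alcohol (ionisation, dehydration), the C5=C6 alkene (protonation beside a quaternary carbon) and the electron-rich diformylphloroglucinol (oxidation, acid-induced loss of the side chain through an o-quinone methide). The real difficulty is the C4–C9' bond, which ties a quaternary carbon to a hindered benzylic stereocentre flanked by two ortho oxygens, together with control of C9' relative to C4. The ring stereocentres C1, C7 and C10 are the second problem. The key step exploits the phenolic C2'–O bond beside C1': an aryne can take up that oxygen and the future C9' carbon at neighbouring positions from a carboxyl group on C4, so the crowded C1'–C9' bond is closed intramolecularly from an acid that cannot enolise.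

## Logic of the disconnections

37 ⇒ 36 ⇒ 35. The two aryl O–CH3 bonds and the O–Si bond are cut last, because the free phenols and the tertiary alcohol are the most sensitive functions. Every earlier step then runs on a less polar, oxidation-resistant compound. The forward steps must be a nucleophilic demethylation (both methoxy groups are ortho to formyl groups) and a desilylation that does not ionise the tertiary centre.

35 ⇒ 34. The C3'–CHO and C5'–CHO bonds are cut. These are the only two free ring positions of 34, so exhaustive formylation needs no regiocontrol and the arene can enter the synthesis as a simple dimethoxy unit. The electrophilic conditions must spare the tertiary silyl ether and C5=C6.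

34 ⇒ 30 (through 33). The C9'–CH2 bond to the isobutyl group and the C9'–H bond are cut, both back to a C9' carbonyl. The isobutyl group then adds to a planar, strongly electrophilic carbon instead of displacing a leaving group beside a quaternary centre, and one stereocentre and one branched chain disappear. The forward step must deliver exactly one hydride before the Grignard reagent, and C4 must direct the face of attack at C9'.

30 ⇒ 29. The O–CO2tBu bond is cut; the carbonate is only the trigger for the previous operation and must go on the hindered, hydrogen-bonded phenol.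

29 ⇒ 25 + 5 (through 26, 27, 28). The C1'–C9' and C2'–O bonds are cut together. This reduces the arene to a derivative of a commercial phenol and the terpene to an acid without the C9' stereocentre. The forward step needs an aprotic medium, a preformed carboxylate and the regiocontrol of the methoxy group beside the triple bond.

5 ⇒ 2 ⇒ 1. The aryl C–Si and O–S bonds are traced back to a C–Br bond ortho to the hydroxyl group, which demands bromination between OH and OMe.

25 ⇒ 24 ⇒ 22 ⇒ 20. Only functional groups are removed: the O–CH3 bond of the C4 ester, the C9 oxygen, and the C8–CO2Me bond with the enol O–Si bond. These are the residues of the three-carbon partner of the annulation. The forward steps must distinguish the two esters and must not epimerise C10.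

20 ⇒ 18 + 10 (through 19). The C7–C8 and C1–C10 bonds are cut. One operation then builds the seven-membered ring, places C5=C6 and sets C1, C7 and C10. It demands a (Z) alkene at C6=C7, a (Z) silyl enol ether in 10 and catalyst control of the alkene face.

10 ⇒ 9 ⇒ 8. The enol O–Si bond and the C=N2 unit are removed, leaving a commercial β-keto ester.

18 ⇒ 17 ⇒ 16 + 7. The (Z) alkene is related to an alkyne and the C5–C6 bond is cut between an sp2 and an sp carbon. This gives a convergent, geometry-defined diene; the semireduction must stop at the diene.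

7 ⇒ 6. The O–Si bond is cut; the protection must precede all metal-mediated steps.

16 ⇒ 15 ⇒ 13 (through 14) ⇒ 11 + 12. The enol O–S bond and then the C4–CH3 bond are cut. The quaternary centre is made first, on a commercial β-keto ester, under control of a recoverable amino ester.

## Other disconnections considered

Alternative 1: The cut is at aryl–C9' and C3–C4, so the C4/C9' dyad comes from the alkene of the (Z)-alkenylcyclobutanol A2. In the forward step the diazonium salt A3, Ph3PAuCl and Ru(bpy)3(PF6)2 under visible light give an aryl–gold species that activates the alkene. A ring CH2 migrates from the carbinol carbon to C4 while the aryl group ends on C9', giving the cyclopentanone A1.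
- In favour: the addition is anti and stereospecific, so the (Z) geometry of A2 fixes C9' relative to C4 by mechanism. On this point it is better than the chosen plan, where C9' depends on a conformational bias in step 17. A2 is also only a few steps from simple materials.
- Against: A3 is an electron-rich, doubly ortho-substituted diazonium salt, a poor and unstable aryl donor, and the alkene is trisubstituted. No reliable absolute control exists for this reaction type, so A1 would need resolution.
- Comparison: A1 still lacks the whole seven-membered ring. The three ring stereocentres would have to be built from the C5 ketone with the bulky arylalkyl group already beside the reacting site, and formylation and deprotection remain. The early steps are shorter, but the total is no shorter than the chosen plan, and absolute stereocontrol is weaker.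

Alternative 2: The cut is at C7–C8 and C1–C10, with the arylated side chain already on C4. In the forward step Rh2(S-PTAD)4 or its mirror image converts diazo ester 10 into a carbenoid that cyclopropanates the (Z) alkene of diene A5; Cope rearrangement gives A4.
- In favour: mechanistically it is the same event as step 11 of the chosen plan, so it is its equal for C1, C7 and C10. The arene already carries its two one-carbon groups as esters, so no electrophilic formylation is run on the acid-sensitive terpene. On that point it is better.
- Against: A5 needs the C4/C9' dyad beforehand, so the hardest bond must be solved on a small ring anyway. The large C4 substituent sits beside the diene and may oppose the catalyst. Three kinds of ester must be told apart later, and the aryl esters need reduction and re-oxidation.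
- Comparison: the chosen plan keeps the annulation substrate small (18) and uses the C4 ester twice, as the activating group of the starting β-keto ester and as the acyl donor of the key step. The step count of alternative 2 is expected to be equal or higher.

Alternative 3: The cut is at C1=C2 and C5=C6, both formed by metathesis from the acyclic dienyne A7. In the forward step second-generation Grubbs catalyst initiates at the vinyl group of the allylic alcohol, the carbene adds to the alkyne to close the cyclopentene, and the new carbene closes the cycloheptene, giving the dienol A6.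
- In favour: both rings form in one catalytic step without diazo compounds, and the complete side chain is in place so no late o-quinone methide step is needed. On ring-forming economy and reagent safety it is better than the chosen plan.
- Against: A7 is an open chain with five stereocentres, including the contiguous C9'–C4–C3 triad and a quaternary propargylic carbon. Its assembly is harder than the problem it solves. The alkyne is flanked by a quaternary and a branched carbon, which slows the enyne step.
- Comparison: A6 still has C1=C2 and a C3 hydroxyl group. C1 would have to be set afterwards by a selective 1,2-reduction of a conjugated diene, and C3 deoxygenated. The chosen plan sets C1, C7 and C10 in one concerted event and should be shorter overall.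

Key step: step 15

Notation: TBS = tert-butyldimethylsilyl; "octahydroazulene" always means the 1,2,3,4,7,8,9,10-octahydro isomer (C5=C6) with the locants defined above.

Remark on the fixed structures: acid 25 and ketone 29 agree with the target atom for atom and centre for centre. C4 has the spatial arrangement of the target; its descriptor is S there only because the carboxyl or acyl carbon outranks C5. No correction is needed. The one change of design is that 25 enters the key step as its cesium salt.

Assumption 1: the lithio-enamine from tert-butyl D-valinate is taken to be methylated, in toluene with hexamethylphosphoramide, on the face that leads to (S)-15; if the sense is the reverse, tert-butyl L-valinate is used and nothing else changes.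

Assumption 2: Rh2(S-PTAD)4 (dirhodium tetrakis[(S)-N-phthaloyl-1-adamantylglycinate]) is taken as the antipode that attacks the alkene face of 18 leading to 19; if it proves to be the other one, Rh2(R-PTAD)4 is used.

## Route

Step 1
Reactants: 1 3,5-dimethoxyphenol
Product: 2 2-bromo-3,5-dimethoxyphenol
Conditions: NBS, CH2Cl2, −78 °C to rt
Reagents that add atoms: N-bromosuccinimide, O=C1CCC(=O)N1Br
Why: Electrophilic aromatic bromination; the position between OH and OMe (ortho to the hydroxyl, para to a methoxy group) should react first at low temperature, and the minor para-bromo isomer is removed by chromatography.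

Step 2
Reactants: 2 2-bromo-3,5-dimethoxyphenol
Product: 5 3,5-dimethoxy-2-(trimethylsilyl)phenyl trifluoromethanesulfonate, via aryl trimethylsilyl ether 3 (not isolated), via lithium 2-silylphenolate 4 (not isolated)
Conditions: (Me3Si)2NH, THF, 70 °C; evaporate; n-BuLi, THF, −100 °C; Tf2O, −100 to −78 °C
Reagents that add atoms: hexamethyldisilazane, C[Si](C)(C)N[Si](C)(C)C; trifluoromethanesulfonic anhydride, O=S(=O)(OS(=O)(=O)C(F)(F)F)C(F)(F)F
Why: O-silylation, bromine–lithium exchange and retro-Brook 1,3-shift of silicon from oxygen to carbon give phenolate 4, which is trapped as the triflate; this is the standard way to 2-silylaryl triflates.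

Step 3
Reactants: 6 2-methylbut-3-yn-2-ol
Product: 7 tert-butyldimethyl[(2-methylbut-3-yn-2-yl)oxy]silane
Conditions: TBSOTf, 2,6-lutidine, CH2Cl2, 0 °C to rt
Reagents that add atoms: tert-butyldimethylsilyl trifluoromethanesulfonate, CC(C)(C)[Si](C)(C)OS(=O)(=O)C(F)(F)F
Why: Silylation of a tertiary propargylic alcohol with a silyl triflate and a hindered base; the group keeps the oxygen away from the rhodium carbenoid and from Lewis acids later.

Step 4
Reactants: 8 methyl 3-oxopentanoate
Product: 9 methyl 2-diazo-3-oxopentanoate
Conditions: 4-acetamidobenzenesulfonyl azide, Et3N, MeCN, 0 °C to rt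
Reagents that add atoms: 4-acetamidobenzenesulfonyl azide, CC(=O)Nc1ccc(cc1)S(=O)(=O)N=[N+]=[N-]
Why: Regitz diazo transfer to the active methylene group of a β-keto ester.

Step 5
Reactants: 9 methyl 2-diazo-3-oxopentanoate
Product: 10 methyl (3Z)-3-(TBSO)-2-diazopent-3-enoate
Conditions: TBSOTf, Et3N, CH2Cl2, 0 °C
Reagents that add atoms: tert-butyldimethylsilyl trifluoromethanesulfonate, CC(C)(C)[Si](C)(C)OS(=O)(=O)C(F)(F)F
Why: Soft enolisation and O-silylation of the α-diazo ketone; the (Z) enol ether, with the methyl group trans to the diazo carbon, is favoured because it avoids allylic strain with the diazo ester.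

Step 6
Reactants: 11 methyl 2-oxocyclopentane-1-carboxylate; 12 tert-butyl D-valinate
Product: 13 methyl 2-{[(2R)-1-tert-butoxy-3-methyl-1-oxobutan-2-yl]amino}cyclopent-1-ene-1-carboxylate
Conditions: TsOH (cat.), toluene, reflux with removal of water
Reagents that add atoms: none
Why: Condensation of the β-keto ester with the amino ester gives the hydrogen-bonded enamino ester, the substrate for auxiliary-controlled alkylation.

Step 7
Reactants: 13 methyl 2-{[(2R)-1-tert-butoxy-3-methyl-1-oxobutan-2-yl]amino}cyclopent-1-ene-1-carboxylate
Product: 15 methyl (1S)-1-methyl-2-oxocyclopentane-1-carboxylate, via methylated imine 14 (not isolated)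
Conditions: LiN(iPr)2, toluene, −78 °C; hexamethylphosphoramide; MeI, −78 to −40 °C; then 1 M aq. HCl, rt
Reagents that add atoms: iodomethane, CI; water, O
Why: The lithiated enamine is chelated by the valine ester carbonyl and should be methylated at C4 on the Re face under these conditions (alkylation of a chiral lithio-enamine of a β-keto ester); mild acid hydrolysis of imine 14 releases 15 and the auxiliary. C4 is set here and, being quaternary, cannot epimerise later.

Step 8
Reactants: 15 methyl (1S)-1-methyl-2-oxocyclopentane-1-carboxylate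
Product: 16 methyl (1S)-1-methyl-2-[(trifluoromethanesulfonyl)oxy]cyclopent-2-ene-1-carboxylate
Conditions: KN(SiMe3)2, THF, −78 °C; PhNTf2, −78 to 0 °C
Reagents that add atoms: N-phenylbis(trifluoromethanesulfonimide), O=S(=O)(N(c1ccccc1)S(=O)(=O)C(F)(F)F)C(F)(F)F
Why: Only C1 carries α-hydrogens, so deprotonation and O-triflation give a single enol triflate.

Step 9
Reactants: 16 methyl (1S)-1-methyl-2-[(trifluoromethanesulfonyl)oxy]cyclopent-2-ene-1-carboxylate; 7 tert-butyldimethyl[(2-methylbut-3-yn-2-yl)oxy]silane
Product: 17 methyl (1S)-2-[3-(TBSO)-3-methylbut-1-yn-1-yl]-1-methylcyclopent-2-ene-1-carboxylate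
Conditions: Pd(PPh3)2Cl2 (cat.), CuI (cat.), Et3N, DMF, rt
Reagents that add atoms: none
Why: Sonogashira coupling of an alkenyl triflate with a terminal alkyne forms the C5–C6 bond.

Step 10
Reactants: 17 methyl (1S)-2-[3-(TBSO)-3-methylbut-1-yn-1-yl]-1-methylcyclopent-2-ene-1-carboxylate
Product: 18 methyl (1S)-2-[(1Z)-3-(TBSO)-3-methylbut-1-en-1-yl]-1-methylcyclopent-2-ene-1-carboxylate
Conditions: H2 (1 atm), Pd/CaCO3 poisoned with Pb(OAc)2, quinoline, hexane–EtOAc, rt
Reagents that add atoms: none
Why: Lindlar semihydrogenation gives the (Z) alkene by syn addition of hydrogen; the trisubstituted ring alkene beside the quaternary carbon should not be reduced.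

Step 11
Reactants: 18 methyl (1S)-2-[(1Z)-3-(TBSO)-3-methylbut-1-en-1-yl]-1-methylcyclopent-2-ene-1-carboxylate; 10 methyl (3Z)-3-(TBSO)-2-diazopent-3-enoate
Product: 20 dimethyl (1R,4S,7S,10S)-9-(TBSO)-7-[2-(TBSO)propan-2-yl]-4,10-dimethyl-1,2,3,4,7,10-hexahydroazulene-4,8-dicarboxylate, via cis-divinylcyclopropane 19 (not isolated)
Conditions: Rh2(S-PTAD)4 (1 mol%), hexanes, −26 °C to rt, slow addition of 10; then 60 °C
Reagents that add atoms: none
Why: Tandem cyclopropanation and Cope rearrangement (formal [4+3]): the donor/acceptor rhodium carbenoid from 10 should add to the cis-disubstituted C6=C7 alkene and not to the hindered ring alkene, with both alkene substituents cis to the siloxyvinyl group, and 19 then rearranges through a boat transition state. The boat places H1 and H10 inside and the C7 side chain on the same face, which fixes C1, C7 and C10 relative to one another, while the chiral carboxylate ligands choose the alkene face and so the absolute sense and the relation to C4.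

Step 12
Reactants: 20 dimethyl (1R,4S,7S,10S)-9-(TBSO)-7-[2-(TBSO)propan-2-yl]-4,10-dimethyl-1,2,3,4,7,10-hexahydroazulene-4,8-dicarboxylate
Product: 22 methyl (1R,4S,7R,10S)-7-[2-(TBSO)propan-2-yl]-4,10-dimethyl-9-oxooctahydroazulene-4-carboxylate, via β-keto ester 21 (not isolated)
Conditions: Bu4NF, AcOH, THF, 0 °C; evaporate; LiCl, H2O, DMSO, 130 °C
Reagents that add atoms: none
Why: Buffered fluoride cleaves only the silyl enol ether (the tertiary silyl ether is far slower), and Krapcho dealkoxycarbonylation removes the activated C8 ester while the hindered, unactivated C4 ester stays. The enolate formed on loss of CO2 lies toward C8, so C10 is not touched.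

Step 13
Reactants: 22 methyl (1R,4S,7R,10S)-7-[2-(TBSO)propan-2-yl]-4,10-dimethyl-9-oxooctahydroazulene-4-carboxylate
Product: 24 methyl (1R,4S,7R,10R)-7-[2-(TBSO)propan-2-yl]-4,10-dimethyloctahydroazulene-4-carboxylate, via tosylhydrazone 23 (not isolated)
Conditions: TsNHNH2, MeOH, 50 °C; evaporate; catecholborane, CHCl3, 0 °C to rt; NaOAc·3H2O, 60 °C
Reagents that add atoms: none
Why: Tosylhydrazone formation, hydride reduction with catecholborane and base-induced loss of sulfinate and nitrogen (tosylhydrazone deoxygenation) replace C=O by CH2 without strong base, which limits epimerisation at C10; ester, alkene and silyl ether are inert.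

Step 14
Reactants: 24 methyl (1R,4S,7R,10R)-7-[2-(TBSO)propan-2-yl]-4,10-dimethyloctahydroazulene-4-carboxylate
Product: 25 (1R,4S,7R,10R)-7-[2-(TBSO)propan-2-yl]-4,10-dimethyloctahydroazulene-4-carboxylic acid
Conditions: NaSEt, DMF, 90 °C; then aq. citric acid
Reagents that add atoms: none
Why: The neopentyl-type ester resists attack at the acyl carbon, but its O-methyl group is open to SN2 dealkylation by thiolate.

Step 15
Reactants: 25 (1R,4S,7R,10R)-7-[2-(TBSO)propan-2-yl]-4,10-dimethyloctahydroazulene-4-carboxylic acid; 5 3,5-dimethoxy-2-(trimethylsilyl)phenyl trifluoromethanesulfonate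
Product: 29 (2-hydroxy-4,6-dimethoxyphenyl)[(1R,4S,7R,10R)-7-[2-(TBSO)propan-2-yl]-4,10-dimethyloctahydroazulen-4-yl]methanone, via cesium carboxylate 26 (not isolated), via 3,5-dimethoxybenzyne 27 (not isolated), via ortho-acyloxyaryl anion 28 (not isolated)
Conditions: Cs2CO3, MeOH, rt; evaporate and dry; 5 (1.5 equiv), CsF, THF, 110 °C (sealed tube)
Reagents that add atoms: none
Why: Fluoride removes the trimethylsilyl group of 5 and triflate leaves, so aryne 27 is released slowly in an aprotic medium that already holds carboxylate 26. The carboxylate oxygen adds to the aryne carbon remote from the flanking methoxy group, because the charge then develops at the carbon ortho to that inductively withdrawing oxygen, giving aryl anion 28. This anion attacks its own ester carbonyl through a four-membered alkoxide that opens to the ortho-acyl phenoxide, a 1,3 shift of the acyl group from oxygen to carbon of the anionic Fries kind; the closest known reaction type is the insertion of arynes from 2-silylaryl triflates and CsF into the C–O bond of carboxylic acids to give ortho-hydroxyaryl ketones. No ring is closed in the product (the four-membered alkoxide is a transient 4-exo-trig adduct) and no stereocentre is formed; C4 is quaternary, so neither enolisation nor epimerisation can compete. The step needs regioselectivity, which the methoxy group beside the triple bond secures by placing OH on the unflanked carbon and the acyl group between OH and OMe. It needs acyl transfer in preference to protonation of 28, which the preformed cesium salt and the lack of acidic hydrogens in THF secure, and it needs monoarylation, which the chelated, flanked product phenoxide and the small excess of 5 secure. The tertiary silyl ether should survive because CsF is barely soluble in THF and the Si–O bond is shielded by the tertiary carbon.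

Step 16
Reactants: 29 (2-hydroxy-4,6-dimethoxyphenyl)[(1R,4S,7R,10R)-7-[2-(TBSO)propan-2-yl]-4,10-dimethyloctahydroazulen-4-yl]methanone
Product: 30 tert-butyl 2-{[(1R,4S,7R,10R)-7-[2-(TBSO)propan-2-yl]-4,10-dimethyloctahydroazulen-4-yl]carbonyl}-3,5-dimethoxyphenyl carbonate
Conditions: Boc2O, iPr2NEt, DMAP (cat.), CH2Cl2, rt
Reagents that add atoms: di-tert-butyl dicarbonate, CC(C)(C)OC(=O)OC(=O)OC(C)(C)C
Why: Acylation of the phenol with Boc2O under nucleophilic catalysis; the aryl carbonate is the trigger of the o-quinone methide sequence.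

Step 17
Reactants: 30 tert-butyl 2-{[(1R,4S,7R,10R)-7-[2-(TBSO)propan-2-yl]-4,10-dimethyloctahydroazulen-4-yl]carbonyl}-3,5-dimethoxyphenyl carbonate
Product: 34 2-{(1S)-1-[(1R,4R,7R,10R)-7-[2-(TBSO)propan-2-yl]-4,10-dimethyloctahydroazulen-4-yl]-3-methylbutyl}-3,5-dimethoxyphenol, via lithium benzylic alkoxide 31 (not isolated), via benzylic carbonate phenoxide 32 (not isolated), via o-quinone methide 33 (not isolated)
Conditions: LiBHEt3 (1.05 equiv), THF, −78 °C; then iBuMgBr (4 equiv), −78 °C to rt; aq. NH4Cl
Reagents that add atoms: isobutylmagnesium bromide, CC(C)C[Mg]Br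
Why: One-pot o-quinone methide alkylation: a single hydride gives alkoxide 31, the carbonate moves to the benzylic oxygen (32), and magnesium-assisted loss of tert-butyl carbonate gives 33, which cannot tautomerise because C4 bears no hydrogen and which adds the Grignard reagent at C9' with rearomatisation. C9' is set by C4: with the quinone methide plane anti to C5, the reagent should enter past the C4 methyl group and opposite the C3 methylene, which corresponds to the (S) configuration.

Step 18
Reactants: 34 2-{(1S)-1-[(1R,4R,7R,10R)-7-[2-(TBSO)propan-2-yl]-4,10-dimethyloctahydroazulen-4-yl]-3-methylbutyl}-3,5-dimethoxyphenol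
Product: 35 4-hydroxy-2,6-dimethoxy-5-{(1S)-1-[(1R,4R,7R,10R)-7-[2-(TBSO)propan-2-yl]-4,10-dimethyloctahydroazulen-4-yl]-3-methylbutyl}benzene-1,3-dicarbaldehyde
Conditions: Cl2CHOMe, TiCl4, CH2Cl2, −78 to −10 °C; then ice-water
Reagents that add atoms: dichloromethyl methyl ether, COC(Cl)Cl; water, O
Why: Rieche formylation; both free ring positions are ortho or para to three oxygen donors, so exhaustive reaction gives the dialdehyde, and the titanium phenoxide keeps the ring activated after the first formyl group is in place. Low temperature is used to spare the hindered tertiary silyl ether and the alkene.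

Step 19
Reactants: 35 4-hydroxy-2,6-dimethoxy-5-{(1S)-1-[(1R,4R,7R,10R)-7-[2-(TBSO)propan-2-yl]-4,10-dimethyloctahydroazulen-4-yl]-3-methylbutyl}benzene-1,3-dicarbaldehyde
Product: 36 4-hydroxy-5-{(1S)-1-[(1R,4R,7R,10R)-7-(2-hydroxypropan-2-yl)-4,10-dimethyloctahydroazulen-4-yl]-3-methylbutyl}-2,6-dimethoxybenzene-1,3-dicarbaldehyde
Conditions: HF (48% aq.), MeCN, 0 °C to rt
Reagents that add atoms: none
Why: Fluoride-assisted cleavage of the tertiary silyl ether under weakly acidic conditions that the tertiary alcohol, the alkene and the aryl aldehydes should tolerate.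

Step 20
Reactants: 36 4-hydroxy-5-{(1S)-1-[(1R,4R,7R,10R)-7-(2-hydroxypropan-2-yl)-4,10-dimethyloctahydroazulen-4-yl]-3-methylbutyl}-2,6-dimethoxybenzene-1,3-dicarbaldehyde
Product: 37 2,4,6-trihydroxy-5-{(1S)-1-[(1R,4R,7R,10R)-7-(2-hydroxypropan-2-yl)-4,10-dimethyloctahydroazulen-4-yl]-3-methylbutyl}benzene-1,3-dicarbaldehyde
Conditions: NaSEt, DMF, 110 °C; then 1 M HCl, 0 °C
Reagents that add atoms: none
Why: SN2 demethylation by thiolate; both methoxy groups are ortho to a formyl group, so the departing phenoxides are stabilised, and the basic, non-oxidising medium spares the tertiary alcohol and the alkene.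

## Compound list

1 | 3,5-dimethoxyphenol | COc1cc(O)cc(OC)c1 | starting material
2 | 2-bromo-3,5-dimethoxyphenol | COc1cc(O)c(Br)c(OC)c1 | intermediate
3 | (2-bromo-3,5-dimethoxyphenoxy)trimethylsilane | COc1cc(O[Si](C)(C)C)c(Br)c(OC)c1 | intermediate
4 | lithium 3,5-dimethoxy-2-(trimethylsilyl)phenolate | [Li+].COc1cc([O-])c([Si](C)(C)C)c(OC)c1 | intermediate
5 | 3,5-dimethoxy-2-(trimethylsilyl)phenyl trifluoromethanesulfonate | COc1cc(OC)c([Si](C)(C)C)c(OS(=O)(=O)C(F)(F)F)c1 | intermediate
6 | 2-methylbut-3-yn-2-ol | CC(C)(O)C#C | starting material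
7 | tert-butyldimethyl[(2-methylbut-3-yn-2-yl)oxy]silane | C#CC(C)(C)O[Si](C)(C)C(C)(C)C | intermediate
8 | methyl 3-oxopentanoate | CCC(=O)CC(=O)OC | starting material
9 | methyl 2-diazo-3-oxopentanoate | CCC(=O)C(=[N+]=[N-])C(=O)OC | intermediate
10 | methyl (3Z)-3-(TBSO)-2-diazopent-3-enoate | C/C=C(\O[Si](C)(C)C(C)(C)C)C(=[N+]=[N-])C(=O)OC | intermediate
11 | methyl 2-oxocyclopentane-1-carboxylate | COC(=O)C1CCCC1=O | starting material
12 | tert-butyl D-valinate (tert-butyl (2R)-2-amino-3-methylbutanoate) | CC(C)[C@@H](N)C(=O)OC(C)(C)C | starting material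
13 | methyl 2-{[(2R)-1-tert-butoxy-3-methyl-1-oxobutan-2-yl]amino}cyclopent-1-ene-1-carboxylate | COC(=O)C1=C(N[C@H](C(C)C)C(=O)OC(C)(C)C)CCC1 | intermediate
14 | methyl (1S)-2-{[(2R)-1-tert-butoxy-3-methyl-1-oxobutan-2-yl]imino}-1-methylcyclopentane-1-carboxylate | COC(=O)[C@@]1(C)CCCC1=N[C@H](C(C)C)C(=O)OC(C)(C)C | intermediate
15 | methyl (1S)-1-methyl-2-oxocyclopentane-1-carboxylate | COC(=O)[C@@]1(C)CCCC1=O | intermediate
16 | methyl (1S)-1-methyl-2-[(trifluoromethanesulfonyl)oxy]cyclopent-2-ene-1-carboxylate | COC(=O)[C@@]1(C)CCC=C1OS(=O)(=O)C(F)(F)F | intermediate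
17 | methyl (1S)-2-[3-(TBSO)-3-methylbut-1-yn-1-yl]-1-methylcyclopent-2-ene-1-carboxylate | COC(=O)[C@@]1(C)CCC=C1C#CC(C)(C)O[Si](C)(C)C(C)(C)C | intermediate
18 | methyl (1S)-2-[(1Z)-3-(TBSO)-3-methylbut-1-en-1-yl]-1-methylcyclopent-2-ene-1-carboxylate | COC(=O)[C@@]1(C)CCC=C1/C=C\C(C)(C)O[Si](C)(C)C(C)(C)C | intermediate
19 | methyl (1S,2S,3S)-1-[(1Z)-1-(TBSO)prop-1-en-1-yl]-2-[(5S)-5-(methoxycarbonyl)-5-methylcyclopent-1-en-1-yl]-3-[2-(TBSO)propan-2-yl]cyclopropane-1-carboxylate (all three carbon substituents cis) | COC(=O)[C@@]1(C)CCC=C1[C@@H]2[C@H](C(C)(C)O[Si](C)(C)C(C)(C)C)[C@]2(C(=O)OC)/C(O[Si](C)(C)C(C)(C)C)=C/C | intermediate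
20 | dimethyl (1R,4S,7S,10S)-9-(TBSO)-7-[2-(TBSO)propan-2-yl]-4,10-dimethyl-1,2,3,4,7,10-hexahydroazulene-4,8-dicarboxylate | COC(=O)[C@@]1(C)CC[C@H]2C1=C[C@H](C(C)(C)O[Si](C)(C)C(C)(C)C)C(C(=O)OC)=C(O[Si](C)(C)C(C)(C)C)[C@H]2C | intermediate
21 | dimethyl (1R,4S,7S,10S)-7-[2-(TBSO)propan-2-yl]-4,10-dimethyl-9-oxooctahydroazulene-4,8-dicarboxylate (C8 epimers, partly enolised) | COC(=O)[C@@]1(C)CC[C@H]2C1=C[C@H](C(C)(C)O[Si](C)(C)C(C)(C)C)C(C(=O)OC)C(=O)[C@H]2C | intermediate
22 | methyl (1R,4S,7R,10S)-7-[2-(TBSO)propan-2-yl]-4,10-dimethyl-9-oxooctahydroazulene-4-carboxylate | COC(=O)[C@@]1(C)CC[C@H]2C1=C[C@H](C(C)(C)O[Si](C)(C)C(C)(C)C)CC(=O)[C@H]2C | intermediate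
23 | 4-methylbenzenesulfonylhydrazone of 22 at C9 (C=N geometry not defined) | COC(=O)[C@@]1(C)CC[C@H]2C1=C[C@H](C(C)(C)O[Si](C)(C)C(C)(C)C)CC(=NNS(=O)(=O)c3ccc(C)cc3)[C@H]2C | intermediate
24 | methyl (1R,4S,7R,10R)-7-[2-(TBSO)propan-2-yl]-4,10-dimethyloctahydroazulene-4-carboxylate | COC(=O)[C@@]1(C)CC[C@H]2C1=C[C@H](C(C)(C)O[Si](C)(C)C(C)(C)C)CC[C@H]2C | intermediate
25 | (1R,4S,7R,10R)-7-[2-(TBSO)propan-2-yl]-4,10-dimethyloctahydroazulene-4-carboxylic acid | OC(=O)[C@@]1(C)CC[C@H]2C1=C[C@H](C(C)(C)O[Si](C)(C)C(C)(C)C)CC[C@H]2C | intermediate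
26 | cesium (1R,4S,7R,10R)-7-[2-(TBSO)propan-2-yl]-4,10-dimethyloctahydroazulene-4-carboxylate | [Cs+].[O-]C(=O)[C@@]1(C)CC[C@H]2C1=C[C@H](C(C)(C)O[Si](C)(C)C(C)(C)C)CC[C@H]2C | intermediate
27 | 3,5-dimethoxybenzyne (1,2-didehydro-3,5-dimethoxybenzene) | COC1=CC(OC)=CC#C1 | intermediate
28 | cesium 2-(acyloxy)-4,6-dimethoxyphenyl anion, acyl = the acyl group of 25 | [Cs+].COc1cc(OC)[c-]c(OC(=O)[C@@]2(C)CC[C@H]3C2=C[C@H](C(C)(C)O[Si](C)(C)C(C)(C)C)CC[C@H]3C)c1 | intermediate
29 | (2-hydroxy-4,6-dimethoxyphenyl)[(1R,4S,7R,10R)-7-[2-(TBSO)propan-2-yl]-4,10-dimethyloctahydroazulen-4-yl]methanone | O=C(c1c(O)cc(OC)cc1OC)[C@@]1(C)CC[C@H]2C1=C[C@H](C(C)(C)O[Si](C)(C)C(C)(C)C)CC[C@H]2C | intermediate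
30 | tert-butyl 2-{[(1R,4S,7R,10R)-7-[2-(TBSO)propan-2-yl]-4,10-dimethyloctahydroazulen-4-yl]carbonyl}-3,5-dimethoxyphenyl carbonate | O=C(c1c(OC(=O)OC(C)(C)C)cc(OC)cc1OC)[C@@]1(C)CC[C@H]2C1=C[C@H](C(C)(C)O[Si](C)(C)C(C)(C)C)CC[C@H]2C | intermediate
31 | lithium alkoxide from reduction of the C9' ketone of 30 (both C9' epimers; aryl carbonate intact) | [Li+].[O-]C(c1c(OC(=O)OC(C)(C)C)cc(OC)cc1OC)[C@@]1(C)CC[C@H]2C1=C[C@H](C(C)(C)O[Si](C)(C)C(C)(C)C)CC[C@H]2C | intermediate
32 | lithium phenoxide with the tert-butyl carbonate on the C9' oxygen (both C9' epimers) | [Li+].CC(C)(C)OC(=O)OC(c1c([O-])cc(OC)cc1OC)[C@@]1(C)CC[C@H]2C1=C[C@H](C(C)(C)O[Si](C)(C)C(C)(C)C)CC[C@H]2C | intermediate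
33 | 6-{[(1R,4R,7R,10R)-7-[2-(TBSO)propan-2-yl]-4,10-dimethyloctahydroazulen-4-yl]methylidene}-3,5-dimethoxycyclohexa-2,4-dien-1-one (exocyclic geometry not defined) | COC1=CC(=O)C(=C[C@@]2(C)CC[C@H]3C2=C[C@H](C(C)(C)O[Si](C)(C)C(C)(C)C)CC[C@H]3C)C(OC)=C1 | intermediate
34 | 2-{(1S)-1-[(1R,4R,7R,10R)-7-[2-(TBSO)propan-2-yl]-4,10-dimethyloctahydroazulen-4-yl]-3-methylbutyl}-3,5-dimethoxyphenol | CC(C)C[C@H](c1c(O)cc(OC)cc1OC)[C@@]1(C)CC[C@H]2C1=C[C@H](C(C)(C)O[Si](C)(C)C(C)(C)C)CC[C@H]2C | intermediate
35 | 4-hydroxy-2,6-dimethoxy-5-{(1S)-1-[(1R,4R,7R,10R)-7-[2-(TBSO)propan-2-yl]-4,10-dimethyloctahydroazulen-4-yl]-3-methylbutyl}benzene-1,3-dicarbaldehyde | CC(C)C[C@H](c1c(O)c(C=O)c(OC)c(C=O)c1OC)[C@@]1(C)CC[C@H]2C1=C[C@H](C(C)(C)O[Si](C)(C)C(C)(C)C)CC[C@H]2C | intermediate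
36 | 4-hydroxy-5-{(1S)-1-[(1R,4R,7R,10R)-7-(2-hydroxypropan-2-yl)-4,10-dimethyloctahydroazulen-4-yl]-3-methylbutyl}-2,6-dimethoxybenzene-1,3-dicarbaldehyde | CC(C)C[C@H](c1c(O)c(C=O)c(OC)c(C=O)c1OC)[C@@]1(C)CC[C@H]2C1=C[C@H](C(C)(C)O)CC[C@H]2C | intermediate
37 | 2,4,6-trihydroxy-5-{(1S)-1-[(1R,4R,7R,10R)-7-(2-hydroxypropan-2-yl)-4,10-dimethyloctahydroazulen-4-yl]-3-methylbutyl}benzene-1,3-dicarbaldehyde (CNP0281883.3) | CC(C)C[C@H](c1c(O)c(C=O)c(O)c(C=O)c1O)[C@@]1(C)CC[C@H]2C1=C[C@H](C(C)(C)O)CC[C@H]2C | target

## Step count and least certain steps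

Total: 20 steps. Longest linear sequence: 15 steps (steps 6 to 20, from 11 to 37). The side branches are steps 1–2 (aryne precursor 5), step 3 (alkyne 7) and steps 4–5 (diazo ester 10).

Step 15 (key step).
- What may go wrong: protonation of the aryl anion before it reaches the carbonyl, so that O-arylation stops without acyl migration. The acyl carbon is neopentyl-like, which slows the four-centre shift. A second arylation of the product phenoxide and slow fluoride attack on the tertiary silyl ether at 110 °C are lesser risks.
- Fallback: it sets out from 25 and 2 and comes back at 29. Acid 25 is converted with 1-chloro-N,N,2-trimethylprop-1-en-1-amine into the acid chloride F1. F1 acylates bromophenol 2 (Et3N, DMAP) to give the 2-bromo-3,5-dimethoxyphenyl ester F2. Bromine–lithium exchange with n-BuLi at −100 °C gives the ortho-lithiated ester F3, the lithium counterpart of 28 in a medium without proton donors. Its anionic Fries 1,3-acyl shift gives 29 after work-up.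

Step 11.
- What may go wrong: poor face selection when the catalyst and the C4 centre oppose each other; slow cyclopropanation of a cis alkene that carries a tertiary silyloxyalkyl group; insertion of the carbenoid into the allylic C2–H bonds; a sluggish Cope rearrangement, because the C7 side chain points into the boat.
- Fallback: it sets out from 7, 10 and 16 and comes back at 19. Rhodium-catalysed trans-hydroboration of 7 with pinacolborane ([Rh(cod)Cl]2, P(iPr)3, Et3N) gives the (Z)-alkenylboronate F4. Cyclopropanation of F4 with 10 under Rh2(PTAD)4, the required enantiomer being chosen by trial, gives the all-cis cyclopropylboronate F5 under catalyst control alone, with neither the C4 centre nor the allylic C–H bonds of the cyclopentene present. Suzuki–Miyaura coupling of F5 with 16 (Pd(OAc)2, SPhos, K3PO4), with retention at the cyclopropyl carbon, gives 19, which rearranges to 20 on warming.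

Step 17.
- What may go wrong: insufficient or reversed facial selectivity at C9', because the bias of C4 rests on a conformational preference that has not been tested; the methyl group and the C3 methylene differ little in size. Further risks are reduction of the o-quinone methide by β-hydride transfer from the Grignard reagent and attack of hydride on the carbonate.
- Fallback: it sets out from 30 and comes back at 34. The order of the two nucleophiles is reversed. iBuMgBr activated with CeCl3 adds to the ketone of 30; carbonate transfer and elimination assisted by MgBr2·OEt2 give the trisubstituted o-quinone methide F6. NaBH4 then delivers hydride to C9'. Hydrogen now enters where the isobutyl group entered before, so for the same facial preference the opposite configuration at C9' is expected, and whichever order matches the target is kept.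

Step 18.
- What may go wrong: ionisation of the tertiary silyl ether by TiCl4, or addition of the HCl that is set free to the C5=C6 alkene followed by skeletal rearrangement beside the quaternary carbon; incomplete second formylation.
- Fallback: it sets out from 34 and comes back at 35. Magnesium-mediated ortho-formylation (MgCl2, Et3N, paraformaldehyde, MeCN, reflux) puts the first formyl group beside the hydroxyl group without strong acid and gives the monoaldehyde F7. Vilsmeier–Haack formylation (POCl3, DMF) of the remaining position between the two methoxy groups then gives 35.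

## Further compounds

F1 | step 15 | (1R,4S,7R,10R)-7-[2-(TBSO)propan-2-yl]-4,10-dimethyloctahydroazulene-4-carbonyl chloride | ClC(=O)[C@@]1(C)CC[C@H]2C1=C[C@H](C(C)(C)O[Si](C)(C)C(C)(C)C)CC[C@H]2C
F2 | step 15 | 2-bromo-3,5-dimethoxyphenyl (1R,4S,7R,10R)-7-[2-(TBSO)propan-2-yl]-4,10-dimethyloctahydroazulene-4-carboxylate | COc1cc(OC)c(Br)c(OC(=O)[C@@]2(C)CC[C@H]3C2=C[C@H](C(C)(C)O[Si](C)(C)C(C)(C)C)CC[C@H]3C)c1
F3 | step 15 | 2-lithio-3,5-dimethoxyphenyl (1R,4S,7R,10R)-7-[2-(TBSO)propan-2-yl]-4,10-dimethyloctahydroazulene-4-carboxylate | COc1cc(OC)c([Li])c(OC(=O)[C@@]2(C)CC[C@H]3C2=C[C@H](C(C)(C)O[Si](C)(C)C(C)(C)C)CC[C@H]3C)c1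
F4 | step 11 | tert-butyldimethyl{[(3Z)-2-methyl-4-(4,4,5,5-tetramethyl-1,3,2-dioxaborolan-2-yl)but-3-en-2-yl]oxy}silane | CC(C)(O[Si](C)(C)C(C)(C)C)/C=C\B1OC(C)(C)C(C)(C)O1
F5 | step 11 | methyl 1-[(1Z)-1-(TBSO)prop-1-en-1-yl]-2-(4,4,5,5-tetramethyl-1,3,2-dioxaborolan-2-yl)-3-[2-(TBSO)propan-2-yl]cyclopropane-1-carboxylate (all-cis, configuration as in 19) | CC1(C)OB(OC1(C)C)[C@@H]2[C@H](C(C)(C)O[Si](C)(C)C(C)(C)C)[C@]2(C(=O)OC)/C(O[Si](C)(C)C(C)(C)C)=C/C
F6 | step 17 | 6-{1-[(1R,4S,7R,10R)-7-[2-(TBSO)propan-2-yl]-4,10-dimethyloctahydroazulen-4-yl]-3-methylbutylidene}-3,5-dimethoxycyclohexa-2,4-dien-1-one (exocyclic geometry not defined) | COC1=CC(=O)C(=C(CC(C)C)[C@@]2(C)CC[C@H]3C2=C[C@H](C(C)(C)O[Si](C)(C)C(C)(C)C)CC[C@H]3C)C(OC)=C1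
F7 | step 18 | 2-hydroxy-4,6-dimethoxy-3-{(1S)-1-[(1R,4R,7R,10R)-7-[2-(TBSO)propan-2-yl]-4,10-dimethyloctahydroazulen-4-yl]-3-methylbutyl}benzaldehyde | CC(C)C[C@H](c1c(O)c(C=O)c(OC)cc1OC)[C@@]1(C)CC[C@H]2C1=C[C@H](C(C)(C)O[Si](C)(C)C(C)(C)C)CC[C@H]2C
A1 | alternative 1 | (2R)-2-methyl-2-[(1R)-3-methyl-1-(2,4,6-trimethoxyphenyl)butyl]cyclopentan-1-one | CC(C)C[C@H](c1c(OC)cc(OC)cc1OC)[C@@]1(C)CCCC1=O
A2 | alternative 1 | 1-[(2Z)-5-methylhex-2-en-2-yl]cyclobutan-1-ol | C/C(=C/CC(C)C)C1(O)CCC1
A3 | alternative 1 | 2,4,6-trimethoxybenzenediazonium tetrafluoroborate | COc1cc(OC)c([N+]#N)c(OC)c1.F[B-](F)(F)F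
A4 | alternative 2 | hexahydroazulene [4+3] adduct with the hexasubstituted arene on C9' (C5=C6, C8 ester, C9 silyl enol ether, triethylsilyl ether on the side chain) | CC(C)C[C@H](c1c(OC)c(C(=O)OC)c(OC)c(C(=O)OC)c1OC)[C@@]1(C)CC[C@H]2C1=C[C@H](C(C)(C)O[Si](CC)(CC)CC)C(C(=O)OC)=C(O[Si](C)(C)C(C)(C)C)[C@H]2C
A5 | alternative 2 | (Z)-dienyl cyclopentene with the arylated C9' side chain on C4 and a triethylsilyl ether | CC(C)C[C@H](c1c(OC)c(C(=O)OC)c(OC)c(C(=O)OC)c1OC)[C@@]1(C)CCC=C1/C=C\C(C)(C)O[Si](CC)(CC)CC
A6 | alternative 3 | hydroazulene dienol with C1=C2 and C5=C6, hydroxyl on C3 and the 2,4,6-trimethoxyphenyl side chain | CC(C)C[C@H](c1c(OC)cc(OC)cc1OC)[C@@]1(C)[C@@H](O)C=C2C1=C[C@H](C(C)(C)O[Si](CC)(CC)CC)CC[C@H]2C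
A7 | alternative 3 | acyclic dienyne with the allylic alcohol vinyl group, the C1≡C5 alkyne and the C6 vinyl group | CC(C)C[C@H](c1c(OC)cc(OC)cc1OC)[C@@](C)([C@@H](O)C=C)C#C[C@H](C)CC[C@H](C=C)C(C)(C)O[Si](CC)(CC)CC
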